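The decalin is numbered as a drimane (C1–C10; C11 = CH2O carbon, C12 = exocyclic CH2). Ring B holds the 3-methylidenecyclohexene unit C12=C8–C7=C6 flanked by sp3 C5, C10 and C9, which is the retron of a vinylallene Diels–Alder reaction. An acyclic (E)-enoate (C11, C9=C10), joined through the tether C1–C4 to an (E)-vinylallene (C5=C6–C7=C8=C12) and made from methyl geranate, is cyclised in one Lewis-acid-promoted intramolecular [4+2] step. This step forms C8–C9 and C5–C10, closes rings B and A, and sets C5, C9 and C10 from the single C3 stereocentre. Ester reduction and Mitsunobu etherification with umbelliferone complete the route.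

Key step: step 7

Remark: methyl geranate is assumed to be available commercially as the pure (2E) isomer, and the prenylborane of step 2 is prepared beforehand from (−)-Ipc2BOMe and prenylmagnesium chloride by the standard procedure.

Step 1
Reactants: 1 methyl (2E)-3,7-dimethylocta-2,6-dienoate (methyl geranate)
Product: 3 methyl (2E)-3-methyl-6-oxohex-2-enoate, via secondary ozonide 2 (not isolated)
Conditions: O3 (1 equiv), CH2Cl2, −78 °C; then Me2S, −78 °C to rt
Reagents that add atoms: ozone, O=[O+][O-]
Why: Ozonolysis, in which the electron-rich trisubstituted C6=C7 alkene reacts far faster than the ester-conjugated C2=C3 alkene, so that one equivalent of ozone and reductive cleavage of the ozonide should give the aldehyde with the (E)-enoate intact; no stereocentre is formed.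

Step 2
Reactants: 3 methyl (2E)-3-methyl-6-oxohex-2-enoate
Product: 5 methyl (2E,6R)-6-hydroxy-3,7,7-trimethylnona-2,8-dienoate, via diisopinocampheylborinate 4 (not isolated)
Conditions: (−)-Ipc2B(CH2CH=CMe2) [from (+)-α-pinene], Et2O, −78 °C; then NaBO3·4H2O, THF/H2O, rt
Reagents that add atoms: B-(3-methylbut-2-enyl)diisopinocampheylborane, CC(C)=CCB([C@@H]1C[C@@H]2C[C@H]([C@H]1C)C2(C)C)[C@@H]1C[C@@H]2C[C@H]([C@H]1C)C2(C)C
Why: Brown asymmetric allylboration with allylic transposition (reverse prenylation) through a chair Zimmerman–Traxler transition state, in which the isopinocampheyl groups derived from (+)-α-pinene should steer the tertiary allyl terminus to the Si face of the aldehyde and so set the (6R) carbinol next to the new quaternary carbon, the ester being inert at −78 °C.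

Step 3
Reactants: 5 methyl (2E,6R)-6-hydroxy-3,7,7-trimethylnona-2,8-dienoate
Product: 6 methyl (2E,6R)-6-acetoxy-3,7,7-trimethylnona-2,8-dienoate
Conditions: Ac2O, pyridine, DMAP (cat.), CH2Cl2, rt
Reagents that add atoms: acetic anhydride, CC(=O)OC(C)=O
Why: DMAP-catalysed acylation of the hindered secondary alcohol, giving an acetate that masks the hydroxyl during steps 4 to 7 and is removed without an extra operation by the hydride of step 8.

Step 4
Reactants: 6 methyl (2E,6R)-6-acetoxy-3,7,7-trimethylnona-2,8-dienoate
Product: 8 methyl (2E,6R)-6-acetoxy-3,7,7-trimethyl-8-oxooct-2-enoate, via vicinal diol 7 (not isolated)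
Conditions: OsO4 (cat.), NaIO4, 2,6-lutidine, dioxane/H2O, rt
Reagents that add atoms: OsO4 (catalytic oxygen carrier), O=[Os](=O)(=O)=O; sodium periodate (terminal oxidant that restores it), [Na+].[O-]I(=O)(=O)=O
Why: Lemieux–Johnson cleavage, in which OsO4 dihydroxylates the monosubstituted alkene in preference to the electron-poor trisubstituted enoate and NaIO4 cleaves the diol as it forms, with 2,6-lutidine buffering the medium; the C6 stereocentre is not touched.

Step 5
Reactants: 8 methyl (2E,6R)-6-acetoxy-3,7,7-trimethyl-8-oxooct-2-enoate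
Product: 9 methyl (2E,6R,8E)-6-acetoxy-9-iodo-3,7,7-trimethylnona-2,8-dienoate
Conditions: CrCl2, CHI3, THF, 0 °C to rt
Reagents that add atoms: iodoform, IC(I)I
Why: Takai olefination, in which the geminal dichromium species formed from CHI3 and CrCl2 adds to the aldehyde and eliminates, should give the (E)-iodoalkene with the high E preference typical of α-branched aldehydes, and both esters tolerate divalent chromium.

Step 6
Reactants: 9 methyl (2E,6R,8E)-6-acetoxy-9-iodo-3,7,7-trimethylnona-2,8-dienoate
Product: 10 methyl (2E,6R,8E)-6-acetoxy-3,7,7-trimethyldodeca-2,8,10,11-tetraenoate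
Conditions: Bu3SnCH=C=CH2, Pd2(dba)3 (cat.), AsPh3, DMF, rt
Reagents that add atoms: tributyl(propa-1,2-dienyl)stannane, C=C=C[Sn](CCCC)(CCCC)CCCC
Why: Stille coupling, in which oxidative addition of the alkenyl iodide to zerovalent palladium, transfer of the allenyl group from tin and reductive elimination should give the vinylallene with retention of the E geometry under neutral conditions that spare both esters.

Step 7
Reactants: 10 methyl (2E,6R,8E)-6-acetoxy-3,7,7-trimethyldodeca-2,8,10,11-tetraenoate
Product: 11 methyl (1R,4aS,6R,8aR)-6-acetoxy-5,5,8a-trimethyl-2-methylidene-1,2,4a,5,6,7,8,8a-octahydronaphthalene-1-carboxylate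
Conditions: Me2AlCl (2.5 equiv), CH2Cl2 (0.01 M), −78 to 0 °C
Reagents that add atoms: none
Why: Me2AlCl bound to the ester carbonyl lowers the LUMO of the C9=C10 enoate, and the s-cis vinylallene C5=C6–C7=C8(=C12) adds across it in a concerted, asynchronous intramolecular [4+2] cycloaddition that forms C8–C9 and C5–C10 and leaves C8=C12 as the exocyclic methylene next to the new C6=C7 bond. The closest known reactions are Lewis-acid-promoted intramolecular Diels–Alder reactions of deca-2,8,10-trienoates and Diels–Alder reactions of vinylallenes. Ring B is closed as the six-membered cycloadduct ring and ring A as the six-membered ring of the four-carbon tether C1–C4, which adopts a chair in the transition state. Suprafacial addition to the (E)-enoate places the ester on C9 cis to the C10 methyl group, the ester-endo transition state of the (E)-diene gives the trans ring fusion at C5, and the equatorial C3 acetate on the chair tether decides which diene face is attacked, so that the (3R) centre sets the absolute configuration of C5, C9 and C10. The step needs endo over exo closure and attack on one diene face: the complexed ester (secondary orbital overlap, low temperature) should secure the former and the C3 stereocentre next to the gem-dimethyl group the latter, while regiochemistry is fixed by the tether and a 1,5-hydrogen shift of the vinylallene is excluded because C4 carries no hydrogen.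

Step 8
Reactants: 11 methyl (1R,4aS,6R,8aR)-6-acetoxy-5,5,8a-trimethyl-2-methylidene-1,2,4a,5,6,7,8,8a-octahydronaphthalene-1-carboxylate
Product: 12 (2R,4aR,5R,8aS)-5-(hydroxymethyl)-1,1,4a-trimethyl-6-methylidene-1,2,3,4,4a,5,6,8a-octahydronaphthalen-2-ol
Conditions: iBu2AlH (excess), CH2Cl2, −78 to 0 °C; aqueous Rochelle salt work-up
Reagents that add atoms: none
Why: Hydride reduction with iBu2AlH converts the methyl ester into the primary alcohol and cleaves the acetate in the same operation under non-basic conditions, so that the allylic C9 stereocentre is neither epimerised nor brought into conjugation.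

Step 9
Reactants: 12 (2R,4aR,5R,8aS)-5-(hydroxymethyl)-1,1,4a-trimethyl-6-methylidene-1,2,3,4,4a,5,6,8a-octahydronaphthalen-2-ol; 13 umbelliferone (7-hydroxy-2H-chromen-2-one)
Product: 14 7-{[(1R,4aS,6R,8aR)-6-hydroxy-5,5,8a-trimethyl-2-methylidene-1,2,4a,5,6,7,8,8a-octahydronaphthalen-1-yl]methoxy}-2H-chromen-2-one
Conditions: PPh3, DIAD, THF, 0 °C to rt
Reagents that add atoms: none
Why: Mitsunobu etherification, in which the acidic phenol of umbelliferone displaces the activated primary C11 oxyphosphonium group by SN2 reaction while the secondary C3 hydroxyl flanked by the quaternary C4 is too hindered to react; no stereocentre is involved.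

Compound list
1 | methyl (2E)-3,7-dimethylocta-2,6-dienoate (methyl geranate) | COC(=O)/C=C(\C)CCC=C(C)C | starting material
2 | methyl (2E)-5-(5,5-dimethyl-1,2,4-trioxolan-3-yl)-3-methylpent-2-enoate (secondary ozonide, ring CH configuration undefined) | COC(=O)/C=C(\C)CCC1OOC(C)(C)O1 | intermediate (not isolated)
3 | methyl (2E)-3-methyl-6-oxohex-2-enoate | COC(=O)/C=C(\C)CCC=O | intermediate
4 | methyl (2E,6R)-6-[(diisopinocampheylboranyl)oxy]-3,7,7-trimethylnona-2,8-dienoate | COC(=O)/C=C(\C)CC[C@@H](OB([C@@H]1C[C@@H]2C[C@H]([C@H]1C)C2(C)C)[C@@H]1C[C@@H]2C[C@H]([C@H]1C)C2(C)C)C(C)(C)C=C | intermediate (not isolated)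
5 | methyl (2E,6R)-6-hydroxy-3,7,7-trimethylnona-2,8-dienoate | COC(=O)/C=C(\C)CC[C@@H](O)C(C)(C)C=C | intermediate
6 | methyl (2E,6R)-6-acetoxy-3,7,7-trimethylnona-2,8-dienoate | COC(=O)/C=C(\C)CC[C@@H](OC(C)=O)C(C)(C)C=C | intermediate
7 | methyl (2E,6R)-6-acetoxy-8,9-dihydroxy-3,7,7-trimethylnon-2-enoate (both C8 epimers) | COC(=O)/C=C(\C)CC[C@@H](OC(C)=O)C(C)(C)C(O)CO | intermediate (not isolated)
8 | methyl (2E,6R)-6-acetoxy-3,7,7-trimethyl-8-oxooct-2-enoate | COC(=O)/C=C(\C)CC[C@@H](OC(C)=O)C(C)(C)C=O | intermediate
9 | methyl (2E,6R,8E)-6-acetoxy-9-iodo-3,7,7-trimethylnona-2,8-dienoate | COC(=O)/C=C(\C)CC[C@@H](OC(C)=O)C(C)(C)/C=C/I | intermediate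
10 | methyl (2E,6R,8E)-6-acetoxy-3,7,7-trimethyldodeca-2,8,10,11-tetraenoate (drimane numbering: ester carbon C11, enoate C9=C10, tether C1–C4, vinylallene C5=C6–C7=C8=C12) | COC(=O)/C=C(\C)CC[C@@H](OC(C)=O)C(C)(C)/C=C/C=C=C | intermediate
11 | methyl (1R,4aS,6R,8aR)-6-acetoxy-5,5,8a-trimethyl-2-methylidene-1,2,4a,5,6,7,8,8a-octahydronaphthalene-1-carboxylate | C=C1C=C[C@@H]2C(C)(C)[C@H](OC(C)=O)CC[C@@]2(C)[C@@H]1C(=O)OC | intermediate
12 | (2R,4aR,5R,8aS)-5-(hydroxymethyl)-1,1,4a-trimethyl-6-methylidene-1,2,3,4,4a,5,6,8a-octahydronaphthalen-2-ol | C=C1C=C[C@@H]2C(C)(C)[C@H](O)CC[C@@]2(C)[C@@H]1CO | intermediate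
13 | umbelliferone (7-hydroxy-2H-chromen-2-one) | O=c1ccc2ccc(O)cc2o1 | starting material
14 | 7-{[(1R,4aS,6R,8aR)-6-hydroxy-5,5,8a-trimethyl-2-methylidene-1,2,4a,5,6,7,8,8a-octahydronaphthalen-1-yl]methoxy}-2H-chromen-2-one | C=C1C=C[C@@H]2C(C)(C)[C@H](O)CC[C@@]2(C)[C@@H]1COc1ccc2ccc(=O)oc2c1 | target

Total step count: 9. Longest linear sequence: 9 steps (1 to 14).

Steps most likely to fail

Step 7. The cycloaddition may close through the exo transition state (cis ring fusion), attack the other diene face, or lose the vinylallene to Lewis-acid-induced oligomerisation. The fallback changes the dienophile to the more reactive enal and drops the Lewis acid. It sets out from 10: iBu2AlH (CH2Cl2, −78 °C) should reduce both esters to (2E,6R,8E)-3,7,7-trimethyldodeca-2,8,10,11-tetraene-1,6-diol F1. MnO2 (CH2Cl2, rt) should oxidise only the allylic alcohol to (2E,6R,8E)-6-hydroxy-3,7,7-trimethyldodeca-2,8,10,11-tetraenal F2. Heating (toluene, BHT, 80–110 °C) should then cyclise it through the aldehyde-endo transition state to (1R,4aS,6R,8aR)-6-hydroxy-5,5,8a-trimethyl-2-methylidene-1,2,4a,5,6,7,8,8a-octahydronaphthalene-1-carbaldehyde F3, and NaBH4 (MeOH, 0 °C) returns to the route at 12.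

Step 6. Transmetalation through the propargyl form may deliver the skipped enyne in place of the allene, or protodestannylation may outrun coupling. The fallback builds the allene by reductive transposition and sets out from 9. Sonogashira coupling with prop-2-yn-1-ol (Pd(PPh3)2Cl2, CuI, Et3N, rt) should give methyl (2E,6R,8E)-6-acetoxy-12-hydroxy-3,7,7-trimethyldodeca-2,8-dien-10-ynoate F4. Myers allene synthesis (2-nitrobenzenesulfonylhydrazide, PPh3, DEAD, THF, −15 °C to rt) should pass through methyl (2E,6R,8E)-6-acetoxy-3,7,7-trimethyl-12-[1-(2-nitrobenzenesulfonyl)hydrazinyl]dodeca-2,8-dien-10-ynoate F5 and methyl (2E,6R,8E)-6-acetoxy-12-diazenyl-3,7,7-trimethyldodeca-2,8-dien-10-ynoate F6. The latter loses dinitrogen by retro-ene reaction and comes back to the route at 10.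

Step 9. Activation of the β-branched primary alcohol may end in elimination toward the diene, or substitution at C11 may stall. The fallback forms the ether bond at the aryl carbon instead and sets out from 12: palladium-catalysed C–O coupling with 7-bromo-2H-chromen-2-one (Pd2(dba)3, tBuBrettPhos, Cs2CO3, toluene, 80 °C), in which the hindered secondary alcohol should not compete, gives 14 directly, so no new compound arises (F0).

Further compounds
F1 | step 7 | (2E,6R,8E)-3,7,7-trimethyldodeca-2,8,10,11-tetraene-1,6-diol | OC/C=C(\C)CC[C@@H](O)C(C)(C)/C=C/C=C=C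
F2 | step 7 | (2E,6R,8E)-6-hydroxy-3,7,7-trimethyldodeca-2,8,10,11-tetraenal | O=C/C=C(\C)CC[C@@H](O)C(C)(C)/C=C/C=C=C
F3 | step 7 | (1R,4aS,6R,8aR)-6-hydroxy-5,5,8a-trimethyl-2-methylidene-1,2,4a,5,6,7,8,8a-octahydronaphthalene-1-carbaldehyde | C=C1C=C[C@@H]2C(C)(C)[C@H](O)CC[C@@]2(C)[C@@H]1C=O
F4 | step 6 | methyl (2E,6R,8E)-6-acetoxy-12-hydroxy-3,7,7-trimethyldodeca-2,8-dien-10-ynoate | COC(=O)/C=C(\C)CC[C@@H](OC(C)=O)C(C)(C)/C=C/C#CCO
F5 | step 6 | methyl (2E,6R,8E)-6-acetoxy-3,7,7-trimethyl-12-[1-(2-nitrobenzenesulfonyl)hydrazinyl]dodeca-2,8-dien-10-ynoate | COC(=O)/C=C(\C)CC[C@@H](OC(C)=O)C(C)(C)/C=C/C#CCN(N)S(=O)(=O)c1ccccc1[N+](=O)[O-]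
F6 | step 6 | methyl (2E,6R,8E)-6-acetoxy-12-diazenyl-3,7,7-trimethyldodeca-2,8-dien-10-ynoate | COC(=O)/C=C(\C)CC[C@@H](OC(C)=O)C(C)(C)/C=C/C#CCN=N
F0 | step 9 | none | none
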